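**Retrosynthetic overview**

1. The target is a depside. Ring A is the acyl ring (C1 ester carbon, C2 OH, C3 CHO, C4 OH, C5 Cl, C6 CH3); ring B is the methyl ester ring, a 5-chloro-β-orsellinate acylated on its C4 oxygen.
2. The strategy rests on this feature of ring A: the ester-bearing C1 and the methyl-bearing C6 are neighbours and map onto the two alkyne carbons of a but-2-ynoate, while C2(O)–C3(H)–C4(O)–C5(Cl) maps onto a 4-chloro-1,1,3-trioxygenated buta-1,3-diene.
3. Disconnections, backwards: C3–CHO of ring A (Rieche formylation at the only ring C–H); the O-methyl and MOM ethers (BCl3); ring A bonds C1–C2 and C5–C6 by (4+2) cycloaddition with aromatisation through loss of methanol; the aryl ynoate ester; C5–Cl of ring B.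
4. Ring B is bought as methyl β-orsellinate and ring A is the only ring formed. The hindered depside ester is set on the small ynoic acid before ring A exists.
5. The chelated C2 hydroxyl of ring B is masked as its MOM ether only after the more reactive C4 hydroxyl has been acylated. Both ethers are cleaved before the formylation, because an aryl MOM ether is not expected to survive TiCl4.

Key step: step 6

Remark: ring A is numbered from the carbon bearing the depside carbonyl and ring B from the carbon bearing the methyl ester; compounds 1, 2, 5 and 7 are taken as purchasable. The target has no stereocentre, and the only stereochemical element of the route is the Z enol ether of diene 4.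

**Route**

Step 1
Reactants: 1 1,1-dimethoxyethene; 2 chloroacetyl chloride
Product: 3 1-chloro-4,4-dimethoxybut-3-en-2-one
Conditions: 1 (2.2 equiv in all), Et2O, −20 → 0 °C; volatiles removed cold, crude used at once
Reagents that add atoms: none
Why: C-acylation of the nucleophilic ketene acetal by the acid chloride (acylation of a ketene acetal) should give the push–pull enone after proton loss, the second equivalent of 1 trapping HCl as methyl acetate and chloromethane so that no amine is present to quaternise the chloromethyl ketone.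

Step 2
Reactants: 3 1-chloro-4,4-dimethoxybut-3-en-2-one
Product: 4 (Z)-4-chloro-1,1-dimethoxy-3-(trimethylsilyloxy)buta-1,3-diene
Conditions: LiN(iPr)2, THF, −78 °C; Me3SiCl, −78 °C → rt; filtration under argon, short-path distillation
Reagents that add atoms: chlorotrimethylsilane, C[Si](C)(C)Cl
Why: Deprotonation at the only enolisable position (the CH2Cl group) and O-silylation of the enolate (silyl enol ether formation) should give the dienyl silyl ether, the Z geometry (Cl cis to OSiMe3 and trans to the vinyl chain) being the less strained one and the one that keeps chlorine on the outside of the s-cis diene.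

Step 3
Reactants: 5 methyl 2,4-dihydroxy-3,6-dimethylbenzoate (methyl β-orsellinate)
Product: 6 methyl 5-chloro-2,4-dihydroxy-3,6-dimethylbenzoate
Conditions: SO2Cl2 (1.05 equiv), Et2O, 0 °C → rt
Reagents that add atoms: sulfuryl chloride, O=S(=O)(Cl)Cl
Why: Electrophilic aromatic chlorination can only occur at C5, the single unsubstituted ring carbon, which is ortho to the C4 hydroxyl and para to the C2 hydroxyl.

Step 4
Reactants: 6 methyl 5-chloro-2,4-dihydroxy-3,6-dimethylbenzoate; 7 but-2-ynoic acid
Product: 8 methyl 4-(but-2-ynoyloxy)-5-chloro-2-hydroxy-3,6-dimethylbenzoate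
Conditions: DCC, DMAP (cat.), CH2Cl2, 0 °C → rt
Reagents that add atoms: none
Why: Steglich esterification should acylate the free and more acidic C4 phenol, while the C2 hydroxyl, hydrogen-bonded to the ortho methyl ester, stays unreactive (the usual site selectivity of orsellinate acylation).

Step 5
Reactants: 8 methyl 4-(but-2-ynoyloxy)-5-chloro-2-hydroxy-3,6-dimethylbenzoate
Product: 9 methyl 4-(but-2-ynoyloxy)-5-chloro-2-(methoxymethoxy)-3,6-dimethylbenzoate
Conditions: MOMCl, iPr2NEt, CH2Cl2, 0 → 40 °C
Reagents that add atoms: chloromethyl methyl ether, COCCl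
Why: O-alkylation of the chelated phenol by the very electrophilic chloromethyl ether under a hindered, non-nucleophilic amine (Williamson-type acetal ether formation) should spare the aryl ynoate and removes the only acidic proton that could protodesilylate diene 4 in step 6.

Step 6
Reactants: 9 methyl 4-(but-2-ynoyloxy)-5-chloro-2-(methoxymethoxy)-3,6-dimethylbenzoate; 4 (Z)-4-chloro-1,1-dimethoxy-3-(trimethylsilyloxy)buta-1,3-diene
Product: 12 methyl 5-chloro-4-[(5-chloro-4-hydroxy-2-methoxy-6-methylbenzoyl)oxy]-2-(methoxymethoxy)-3,6-dimethylbenzoate, via cycloadduct 10 (not isolated), via aryl trimethylsilyl ether 11 (not isolated)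
Conditions: 4 (3 equiv), toluene (concentrated), 120 °C, sealed tube; then AcOH, aq. THF, rt
Reagents that add atoms: none
Why: The electron-rich diene 4 should add to the electron-poor aryl ynoate 9 in a concerted but strongly asynchronous normal-demand Diels–Alder (4+2) cycloaddition, the closest known reaction type being the cycloaddition–aromatisation of 1,1-dialkoxy-3-silyloxybuta-1,3-dienes with acetylenic esters to give 2-alkoxy-4-hydroxybenzoates. Ring A closes in this intermolecular (4+2) mode as a six-membered carbocycle, bond C5–C6 (diene CHCl terminus to the methyl-bearing alkyne carbon) leading and bond C1–C2 (ester-bearing alkyne carbon to the ketene acetal carbon) following. The regiochemistry needed (chlorine next to methyl, ketal carbon next to the ester) is secured by polarity matching: the CHCl terminus carries the largest HOMO coefficient because both the silyloxy group and the vinylogous ketene acetal push electron density onto it, so it pairs with the beta carbon of the ynoate, and the Z enol ether keeps chlorine on the outside of the s-cis diene where it does not block the approach. In cycloadduct 10 the ketal carbon and the CHCl carbon lie 1,4 across the ring, so aromatisation can only proceed by 1,4-loss of methanol (the ketal carbon has no hydrogen to leave with chloride), which keeps chlorine, methyl and both oxygens in place; the CHCl stereocentre of 10 is transient and racemic, and no stereocentre remains. The aryl ester lowers the LUMO of the ynoate relative to an alkyl ester, which helps an otherwise sluggish beta-methyl dienophile, and the depside linkage is already in place when ring A forms. Mild aqueous acid on work-up should hydrolyse aryl silyl ether 11 to the free C4 phenol without touching the MOM ether or either ester.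

Step 7
Reactants: 12 methyl 5-chloro-4-[(5-chloro-4-hydroxy-2-methoxy-6-methylbenzoyl)oxy]-2-(methoxymethoxy)-3,6-dimethylbenzoate
Product: 13 methyl 5-chloro-4-[(5-chloro-2,4-dihydroxy-6-methylbenzoyl)oxy]-2-hydroxy-3,6-dimethylbenzoate
Conditions: BCl3 (excess), CH2Cl2, −78 → 0 °C; H2O
Reagents that add atoms: none
Why: BCl3 chelates between the depside carbonyl and the ortho methoxy group of ring A and cleaves that methyl ether by chloride attack on the methyl group (chelation-assisted aryl ether dealkylation), and it cleaves the acetal MOM ether at the same time, while the aryl ester and the methyl ester should not be dealkylated at low temperature.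

Step 8
Reactants: 13 methyl 5-chloro-4-[(5-chloro-2,4-dihydroxy-6-methylbenzoyl)oxy]-2-hydroxy-3,6-dimethylbenzoate
Product: 15 methyl 5-chloro-4-[(5-chloro-3-formyl-2,4-dihydroxy-6-methylbenzoyl)oxy]-2-hydroxy-3,6-dimethylbenzoate (CNP0249536.0), via chloro(methoxy)methyl arene 14 (not isolated)
Conditions: Cl2CHOMe, TiCl4 (excess), CH2Cl2, 0 °C → rt; then 1 M aq. HCl
Reagents that add atoms: dichloromethyl methyl ether, COC(Cl)Cl; water, O
Why: In this Rieche formylation the titanium phenoxides direct the methoxychlorocarbenium electrophile ortho to oxygen, and C3 of ring A, flanked by both hydroxyls, is the only ring hydrogen in the molecule (C5 is blocked by chlorine and ring B is fully substituted), the chloro ether 14 being hydrolysed to the aldehyde on acidic work-up.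

**Compound list**

1 | 1,1-dimethoxyethene (ketene dimethyl acetal) | C=C(OC)OC | starting material
2 | chloroacetyl chloride | O=C(Cl)CCl | starting material
3 | 1-chloro-4,4-dimethoxybut-3-en-2-one | COC(OC)=CC(=O)CCl | intermediate
4 | (Z)-4-chloro-1,1-dimethoxy-3-(trimethylsilyloxy)buta-1,3-diene | COC(OC)=C/C(O[Si](C)(C)C)=C/Cl | intermediate
5 | methyl 2,4-dihydroxy-3,6-dimethylbenzoate (methyl β-orsellinate) | COC(=O)c1c(C)cc(O)c(C)c1O | starting material
6 | methyl 5-chloro-2,4-dihydroxy-3,6-dimethylbenzoate | COC(=O)c1c(C)c(Cl)c(O)c(C)c1O | intermediate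
7 | but-2-ynoic acid | CC#CC(=O)O | starting material
8 | methyl 4-(but-2-ynoyloxy)-5-chloro-2-hydroxy-3,6-dimethylbenzoate | CC#CC(=O)Oc1c(C)c(O)c(C(=O)OC)c(C)c1Cl | intermediate
9 | methyl 4-(but-2-ynoyloxy)-5-chloro-2-(methoxymethoxy)-3,6-dimethylbenzoate | CC#CC(=O)Oc1c(C)c(OCOC)c(C(=O)OC)c(C)c1Cl | intermediate
10 | 2-chloro-4-(methoxycarbonyl)-5-(methoxymethoxy)-3,6-dimethylphenyl 3-chloro-6,6-dimethoxy-2-methyl-4-(trimethylsilyloxy)cyclohexa-1,4-diene-1-carboxylate (racemic cycloadduct) | COC1(OC)C=C(O[Si](C)(C)C)C(Cl)C(C)=C1C(=O)Oc1c(C)c(OCOC)c(C(=O)OC)c(C)c1Cl | intermediate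
11 | methyl 5-chloro-4-{[5-chloro-2-methoxy-6-methyl-4-(trimethylsilyloxy)benzoyl]oxy}-2-(methoxymethoxy)-3,6-dimethylbenzoate | COc1cc(O[Si](C)(C)C)c(Cl)c(C)c1C(=O)Oc1c(C)c(OCOC)c(C(=O)OC)c(C)c1Cl | intermediate
12 | methyl 5-chloro-4-[(5-chloro-4-hydroxy-2-methoxy-6-methylbenzoyl)oxy]-2-(methoxymethoxy)-3,6-dimethylbenzoate | COc1cc(O)c(Cl)c(C)c1C(=O)Oc1c(C)c(OCOC)c(C(=O)OC)c(C)c1Cl | intermediate
13 | methyl 5-chloro-4-[(5-chloro-2,4-dihydroxy-6-methylbenzoyl)oxy]-2-hydroxy-3,6-dimethylbenzoate | COC(=O)c1c(C)c(Cl)c(OC(=O)c2c(C)c(Cl)c(O)cc2O)c(C)c1O | intermediate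
14 | methyl 5-chloro-4-({5-chloro-3-[chloro(methoxy)methyl]-2,4-dihydroxy-6-methylbenzoyl}oxy)-2-hydroxy-3,6-dimethylbenzoate (racemic) | COC(=O)c1c(C)c(Cl)c(OC(=O)c2c(C)c(Cl)c(O)c(C(Cl)OC)c2O)c(C)c1O | intermediate
15 | methyl 5-chloro-4-[(5-chloro-3-formyl-2,4-dihydroxy-6-methylbenzoyl)oxy]-2-hydroxy-3,6-dimethylbenzoate | COC(=O)c1c(C)c(Cl)c(OC(=O)c2c(C)c(Cl)c(O)c(C=O)c2O)c(C)c1O | target

**Count and risks**

Total step count: 8. Longest linear sequence: 6 steps (steps 3 to 8, from 5 to 15); the diene arm (steps 1 and 2) joins at step 6.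

Steps most likely to fail:

1. Step 6. The cycloaddition may be too slow: the dienophile carries a beta methyl group and the bonding diene terminus carries chlorine. Diene 4 may then decompose or lose its silyl group at the temperature needed, and some reversed regiochemistry may leak through. Fallback, setting out from 6 and coming back at 13: the depside bond would be made by classical acylation with a preformed ring A acid.
   - Purchased methyl 2,4-dihydroxy-6-methylbenzoate F1 would be chlorinated (SO2Cl2, Et2O, 0 °C) to methyl 5-chloro-2,4-dihydroxy-6-methylbenzoate F2, with any 3-chloro isomer removed by crystallisation.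
   - Benzylation (BnBr, K2CO3, DMF) would give methyl 2,4-bis(benzyloxy)-5-chloro-6-methylbenzoate F3, and saponification (KOH, aq. DMSO, 90 °C) 2,4-bis(benzyloxy)-5-chloro-6-methylbenzoic acid F4.
   - F4 and phenol 6 would be condensed with (CF3CO)2O in toluene, through 2,4-bis(benzyloxy)-5-chloro-6-methylbenzoic trifluoroacetic anhydride F5, at the C4 hydroxyl of 6 to give methyl 4-{[2,4-bis(benzyloxy)-5-chloro-6-methylbenzoyl]oxy}-5-chloro-2-hydroxy-3,6-dimethylbenzoate F6.
   - BCl3 with pentamethylbenzene (CH2Cl2, −78 °C) would remove both benzyl ethers without touching the aryl chlorides and give 13, which enters step 8.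

2. Step 1. The acid chloride may lose HCl to chloroketene and give cyclobutanone-derived products. The chloromethyl ketone 3 may also cyclise by attack of a ketene acetal oxygen on the CH2Cl carbon with loss of chloromethane before it can be silylated. Fallback, setting out from 9 and coming back at 12: chlorine is left out of the diene and put on ring A after the cycloaddition.
   - 1 would be acylated with acetyl chloride to 4,4-dimethoxybut-3-en-2-one F7 and silylated (LiN(iPr)2, Me3SiCl, THF, −78 °C) to 1,1-dimethoxy-3-(trimethylsilyloxy)buta-1,3-diene F8.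
   - F8 and 9 under the conditions of step 6 should give the cycloadduct 2-chloro-4-(methoxycarbonyl)-5-(methoxymethoxy)-3,6-dimethylphenyl 6,6-dimethoxy-2-methyl-4-(trimethylsilyloxy)cyclohexa-1,4-diene-1-carboxylate F9.
   - Loss of methanol would give methyl 5-chloro-4-{[2-methoxy-6-methyl-4-(trimethylsilyloxy)benzoyl]oxy}-2-(methoxymethoxy)-3,6-dimethylbenzoate F10, and work-up methyl 5-chloro-4-[(4-hydroxy-2-methoxy-6-methylbenzoyl)oxy]-2-(methoxymethoxy)-3,6-dimethylbenzoate F11.
   - N-chlorosuccinimide (1 equiv, MeCN, rt) should then chlorinate ring A at C5 (ortho to the hydroxyl, para to the methoxy group, and less crowded than C3) to give 12.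

3. Step 5. Under base the phenoxide, the amine or chloride may add to the ynoate in conjugate fashion, the aryl ester may be transferred between molecules, or alkylation of the chelated hydroxyl may stay incomplete. Fallback, setting out from 6 and coming back at 9: the MOM ether is installed before the ynoate.
   - 6 would be allylated at the non-chelated C4 hydroxyl (allyl bromide, K2CO3, acetone) to methyl 4-(allyloxy)-5-chloro-2-hydroxy-3,6-dimethylbenzoate F12.
   - MOM protection (NaH, MOMCl, DMF) would give methyl 4-(allyloxy)-5-chloro-2-(methoxymethoxy)-3,6-dimethylbenzoate F13.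
   - Deallylation (Pd(PPh3)4 cat., morpholine, THF, rt) would give methyl 5-chloro-4-hydroxy-2-(methoxymethoxy)-3,6-dimethylbenzoate F14.
   - Steglich esterification of F14 with 7 (DCC, DMAP, CH2Cl2) would give 9.

**Further compounds**

F1 | step 6 | methyl 2,4-dihydroxy-6-methylbenzoate (methyl orsellinate, purchased) | COC(=O)c1c(C)cc(O)cc1O
F2 | step 6 | methyl 5-chloro-2,4-dihydroxy-6-methylbenzoate | COC(=O)c1c(C)c(Cl)c(O)cc1O
F3 | step 6 | methyl 2,4-bis(benzyloxy)-5-chloro-6-methylbenzoate | COC(=O)c1c(C)c(Cl)c(OCc2ccccc2)cc1OCc1ccccc1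
F4 | step 6 | 2,4-bis(benzyloxy)-5-chloro-6-methylbenzoic acid | OC(=O)c1c(C)c(Cl)c(OCc2ccccc2)cc1OCc1ccccc1
F5 | step 6 | 2,4-bis(benzyloxy)-5-chloro-6-methylbenzoic trifluoroacetic anhydride | O=C(OC(=O)C(F)(F)F)c1c(C)c(Cl)c(OCc2ccccc2)cc1OCc1ccccc1
F6 | step 6 | methyl 4-{[2,4-bis(benzyloxy)-5-chloro-6-methylbenzoyl]oxy}-5-chloro-2-hydroxy-3,6-dimethylbenzoate | COC(=O)c1c(C)c(Cl)c(OC(=O)c2c(C)c(Cl)c(OCc3ccccc3)cc2OCc2ccccc2)c(C)c1O
F7 | step 1 | 4,4-dimethoxybut-3-en-2-one | COC(OC)=CC(C)=O
F8 | step 1 | 1,1-dimethoxy-3-(trimethylsilyloxy)buta-1,3-diene | COC(OC)=CC(=C)O[Si](C)(C)C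
F9 | step 1 | 2-chloro-4-(methoxycarbonyl)-5-(methoxymethoxy)-3,6-dimethylphenyl 6,6-dimethoxy-2-methyl-4-(trimethylsilyloxy)cyclohexa-1,4-diene-1-carboxylate | COC1(OC)C=C(O[Si](C)(C)C)CC(C)=C1C(=O)Oc1c(C)c(OCOC)c(C(=O)OC)c(C)c1Cl
F10 | step 1 | methyl 5-chloro-4-{[2-methoxy-6-methyl-4-(trimethylsilyloxy)benzoyl]oxy}-2-(methoxymethoxy)-3,6-dimethylbenzoate | COc1cc(O[Si](C)(C)C)cc(C)c1C(=O)Oc1c(C)c(OCOC)c(C(=O)OC)c(C)c1Cl
F11 | step 1 | methyl 5-chloro-4-[(4-hydroxy-2-methoxy-6-methylbenzoyl)oxy]-2-(methoxymethoxy)-3,6-dimethylbenzoate | COc1cc(O)cc(C)c1C(=O)Oc1c(C)c(OCOC)c(C(=O)OC)c(C)c1Cl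
F12 | step 5 | methyl 4-(allyloxy)-5-chloro-2-hydroxy-3,6-dimethylbenzoate | C=CCOc1c(C)c(O)c(C(=O)OC)c(C)c1Cl
F13 | step 5 | methyl 4-(allyloxy)-5-chloro-2-(methoxymethoxy)-3,6-dimethylbenzoate | C=CCOc1c(C)c(OCOC)c(C(=O)OC)c(C)c1Cl
F14 | step 5 | methyl 5-chloro-4-hydroxy-2-(methoxymethoxy)-3,6-dimethylbenzoate | COCOc1c(C)c(O)c(Cl)c(C)c1C(=O)OC
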